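**Plan**
1. Retrosynthesis (rings: A benzene, B the five-membered N-ring, C carbocycle, D cyclic carbamate, E piperidine, F pyrrolidine): cut the carbinolamine C–N of ring E (amine + aldehyde), then the carbamate O–C4a bond of ring D (oxidative closure of a Boc-amine onto indole C3), then rings A/B (Fischer indolisation of a ketone at the future indole C2), then the C–N bond at the quaternary carbon (Hofmann, from a nitrile), and last the two ring-C bonds CMe2–CH and CH2–C(quaternary).
2. These last cuts lead to isopropyl vinyl ketone and an alkylidene cyanoacetate built from D-β-homoproline, which carries ring F.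
3. Forward order: side-chain aldehyde → Knoevenagel acceptor → ring C (step 5) → nitrile to carbamate → rings A/B → exchange of N-protection and ester to aldehyde → ring D → ring E.
4. Stereochemistry: the pyrrolidine centre is bought; the ring-C CH centre is set by the amine catalyst; the quaternary centre is set by substrate control in the same event (nitrile axial) and kept by the Hofmann shift; C4a follows from the carbamate tether; the carbinolamine equilibrates.
5. Enabling feature: in ring C the CMe2 carbon sits on indole C2 and the amino-bearing quaternary carbon lies one CH2 from indole C3. With the indole undone to a C2 ketone, CMe2 is the α'-carbon and the quaternary carbon the γ-carbon of a cyclohexanone, the adduct of a 2-aminodiene from isopropyl vinyl ketone and a two-carbon acceptor.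

Key step: step 5

Assumption: the cinchona amine in step 5 is chosen from its two pseudo-enantiomers so that the (2R) ring centre of 8 is formed.

**Step 1**
Reactants: 1 D-β-homoproline, (R)-2-(pyrrolidin-2-yl)acetic acid
Product: 2 (R)-2-[1-(benzyloxycarbonyl)pyrrolidin-2-yl]acetic acid
Conditions: CbzCl, NaOH, H2O–dioxane, 0 °C → rt; HCl to pH 2
Reagents that add atoms: benzyl chloroformate, O=C(Cl)OCc1ccccc1
Why: Schotten–Baumann N-acylation; the benzyl carbamate is chosen because it survives the acid of the Fischer step and is later exchanged by hydrogenolysis, and the stereocentre is not touched.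

**Step 2**
Reactants: 2 (R)-2-[1-(benzyloxycarbonyl)pyrrolidin-2-yl]acetic acid
Product: 3 benzyl (R)-2-(2-hydroxyethyl)pyrrolidine-1-carboxylate
Conditions: BH3·THF, THF, 0 °C → rt; MeOH, then aq. NaHCO3
Reagents that add atoms: none
Why: Borane reduction of a carboxylic acid, which is chemoselective over the carbamate.

**Step 3**
Reactants: 3 benzyl (R)-2-(2-hydroxyethyl)pyrrolidine-1-carboxylate
Product: 4 benzyl (R)-2-(2-oxoethyl)pyrrolidine-1-carboxylate
Conditions: Dess–Martin periodinane, CH2Cl2, 0 °C → rt
Reagents that add atoms: none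
Why: Dess–Martin oxidation of the primary alcohol under non-basic conditions, so that the β-carbamoyl aldehyde is not opened by elimination; the aldehyde is used at once.

**Step 4**
Reactants: 4 benzyl (R)-2-(2-oxoethyl)pyrrolidine-1-carboxylate
Product: 5 methyl (2E)-4-[(2R)-1-(benzyloxycarbonyl)pyrrolidin-2-yl]-2-cyanobut-2-enoate
Conditions: NCCH2CO2Me, piperidine (10 mol %), AcOH (10 mol %), 4 Å molecular sieves, CH2Cl2, 0 °C → rt
Reagents that add atoms: methyl cyanoacetate, N#CCC(=O)OC
Why: Knoevenagel condensation under buffered piperidinium acetate catalysis; the alkene geometry (E expected) does not matter because it is erased in the Michael addition of step 5.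

**Step 5**
Reactants: 5 methyl (2E)-4-[(2R)-1-(benzyloxycarbonyl)pyrrolidin-2-yl]-2-cyanobut-2-enoate; 6 4-methylpent-1-en-3-one (isopropyl vinyl ketone)
Product: 8 methyl (1R,2R)-2-{[(2R)-1-(benzyloxycarbonyl)pyrrolidin-2-yl]methyl}-1-cyano-3,3-dimethyl-4-oxocyclohexane-1-carboxylate (nitrile cis to the side chain), via open-chain Michael adduct 7 (not isolated)
Conditions: 9-amino-9-deoxy-epi-quinidine or 9-amino-9-deoxy-epi-quinine (20 mol %, using the pseudo-enantiomer that gives 8), 2-fluorobenzoic acid (40 mol %), 6 (3 equiv), toluene, 40 °C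
Reagents that add atoms: none
Why: Proposed new method: the primary amine condenses with 6, whose only α-hydrogen is the isopropyl methine, to a cross-conjugated 2-aminodiene; its gem-dimethyl terminus adds to the β-carbon of 5 (CMe2–CH bond), and the cyanoacetate anion then closes by a 6-endo-trig Michael addition onto the terminal carbon of the vinyl iminium ion (CH2–C(quaternary) bond) before hydrolysis releases 8 and the amine. The closest known reactions are the amine-catalysed formal [4+2] annulations of methyl enones with Knoevenagel acceptors and nitroalkenes and the cinchona primary amine dienamine additions to alkylidene cyanoacetates; new here is the dienamine from an α'-methine of a vinyl ketone, which creates the quaternary CMe2 carbon. The CH stereocentre is set by the catalyst, whose protonated quinuclidine holds the cyano ester while the dienamine is delivered to one face, so the remote pyrrolidine centre is only carried along. The quaternary centre is set by substrate control in the chair-like ring closure: the side chain is equatorial and the in-plane ester avoids the gem-dimethyl carbon, so the slim nitrile becomes axial and cis to the side chain, the place the nitrogen must later occupy. The step needs the aminodiene to choose 5 over a second molecule of 6, which is secured because 5 is much the stronger acceptor and 6 is in excess so that product 8 does not re-enter as a donor; no other regiochemistry is open, since only the methine carbon is nucleophilic and the anion can reach only the vinyl terminus in a six-membered ring.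

**Step 6**
Reactants: 8 methyl (1R,2R)-2-{[(2R)-1-(benzyloxycarbonyl)pyrrolidin-2-yl]methyl}-1-cyano-3,3-dimethyl-4-oxocyclohexane-1-carboxylate
Product: 9 methyl (1R,2R)-2-{[(2R)-1-(benzyloxycarbonyl)pyrrolidin-2-yl]methyl}-1-carbamoyl-3,3-dimethyl-4-oxocyclohexane-1-carboxylate
Conditions: [PtH(PMe2OH){(PMe2O)2H}] (5 mol %), EtOH–H2O 4:1, 80 °C
Reagents that add atoms: water, O
Why: Ghaffar–Parkins platinum-catalysed nitrile hydration, which converts hindered nitriles to primary amides under neutral conditions, so that ketone, ester and carbamate are kept and no base is present to reverse the Michael ring closure.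

**Step 7**
Reactants: 9 methyl (1R,2R)-2-{[(2R)-1-(benzyloxycarbonyl)pyrrolidin-2-yl]methyl}-1-carbamoyl-3,3-dimethyl-4-oxocyclohexane-1-carboxylate
Product: 11 methyl (1S,2R)-1-{[(benzyloxy)carbonyl]amino}-2-{[(2R)-1-(benzyloxycarbonyl)pyrrolidin-2-yl]methyl}-3,3-dimethyl-4-oxocyclohexane-1-carboxylate, via isocyanate 10 (not isolated)
Conditions: PhI(OAc)2, BnOH, ClCH2CH2Cl, 60 °C
Reagents that add atoms: benzyl alcohol, OCc1ccccc1
Why: Hofmann rearrangement with a trivalent iodine oxidant, in which the quaternary carbon shifts to nitrogen with retention so that nitrogen takes over the axial site of the nitrile; benzyl alcohol traps the isocyanate as an acid-stable carbamate, and the step is placed before the indole exists because the oxidant would attack an indole.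

**Step 8**
Reactants: 11 methyl (1S,2R)-1-{[(benzyloxy)carbonyl]amino}-2-{[(2R)-1-(benzyloxycarbonyl)pyrrolidin-2-yl]methyl}-3,3-dimethyl-4-oxocyclohexane-1-carboxylate
Product: 13 methyl (2R,3S)-3-{[(benzyloxy)carbonyl]amino}-2-{[(2R)-1-(benzyloxycarbonyl)pyrrolidin-2-yl]methyl}-1,1-dimethyl-2,3,4,9-tetrahydro-1H-carbazole-3-carboxylate, via phenylhydrazone 12 (not isolated)
Conditions: PhNHNH2, AcOH, 90 °C
Reagents that add atoms: phenylhydrazine, NNc1ccccc1
Why: Fischer indole synthesis; the ketone can form an ene-hydrazine only towards its CH2 side because the other α-carbon is quaternary, so the [3,3] shift places CMe2 on indole C2, and the benzyl carbamates and the ester are stable to acetic acid.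

**Step 9**
Reactants: 13 methyl (2R,3S)-3-{[(benzyloxy)carbonyl]amino}-2-{[(2R)-1-(benzyloxycarbonyl)pyrrolidin-2-yl]methyl}-1,1-dimethyl-2,3,4,9-tetrahydro-1H-carbazole-3-carboxylate
Product: 15 methyl (2R,3S)-3-[(tert-butoxycarbonyl)amino]-2-{[(2R)-1-(tert-butoxycarbonyl)pyrrolidin-2-yl]methyl}-1,1-dimethyl-2,3,4,9-tetrahydro-1H-carbazole-3-carboxylate, via diamino ester 14 (not isolated)
Conditions: H2 (1 atm), 10% Pd/C, Boc2O, MeOH–THF, rt → 40 °C
Reagents that add atoms: di-tert-butyl dicarbonate, CC(C)(C)OC(=O)OC(=O)OC(C)(C)C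
Why: Hydrogenolysis of both benzyl carbamates with in situ Boc protection, which stops the freed pyrrolidine from lactamising onto the ester, gives the ring-C nitrogen the tert-butyl carbamate needed in step 11 and gives the pyrrolidine an acid-labile group for the end.

**Step 10**
Reactants: 15 methyl (2R,3S)-3-[(tert-butoxycarbonyl)amino]-2-{[(2R)-1-(tert-butoxycarbonyl)pyrrolidin-2-yl]methyl}-1,1-dimethyl-2,3,4,9-tetrahydro-1H-carbazole-3-carboxylate
Product: 16 tert-butyl (2R)-2-{[(2R,3S)-3-[(tert-butoxycarbonyl)amino]-3-formyl-1,1-dimethyl-2,3,4,9-tetrahydro-1H-carbazol-2-yl]methyl}pyrrolidine-1-carboxylate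
Conditions: i-Bu2AlH (4 equiv), CH2Cl2, −78 °C; aq. potassium sodium tartrate
Reagents that add atoms: none
Why: Partial reduction of an ester to the aldehyde; the aluminium-chelated tetrahedral adduct of the neopentyl α-carbamoyl ester should persist at −78 °C and collapse only on work-up, the two N–H groups taking up the extra hydride equivalents.

**Step 11**
Reactants: 16 tert-butyl (2R)-2-{[(2R,3S)-3-[(tert-butoxycarbonyl)amino]-3-formyl-1,1-dimethyl-2,3,4,9-tetrahydro-1H-carbazol-2-yl]methyl}pyrrolidine-1-carboxylate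
Product: 17 tert-butyl (2R)-2-{[(2R,3S,4aS)-3-formyl-1,1-dimethyl-3,4a-(epiminocarbonyloxy)-2,3,4,4a-tetrahydro-1H-carbazol-2-yl]methyl}pyrrolidine-1-carboxylate (cyclic carbamate, N on C3 and O on C4a)
Conditions: PhI(OAc)2, CH2Cl2, −20 °C → rt
Reagents that add atoms: none
Why: Oxidative dearomatising cyclisation with a trivalent iodine reagent (related to halocyclisation of Boc-amines to cyclic carbamates and to PhI(OAc)2 dearomatisation of 2,3-disubstituted indoles): the indole N–H binds iodine, the Boc carbonyl oxygen on the axial nitrogen attacks C4a in a six-membered ring and can only reach the face syn to nitrogen, which fixes the C4a centre, and PhI and the tert-butyl group (as isobutene) leave.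

**Step 12**
Reactants: 17 tert-butyl (2R)-2-{[(2R,3S,4aS)-3-formyl-1,1-dimethyl-3,4a-(epiminocarbonyloxy)-2,3,4,4a-tetrahydro-1H-carbazol-2-yl]methyl}pyrrolidine-1-carboxylate
Product: 19 penicimutamide B, via amino aldehyde 18 (not isolated)
Conditions: CF3CO2H, CH2Cl2, 0 °C → rt; then aq. NaHCO3
Reagents that add atoms: none
Why: Acidolysis of the Boc group, after which the free pyrrolidine nitrogen adds to the neighbouring aldehyde (6-exo-trig carbinolamine formation); the addition is reversible, so the hydroxyl should settle in the axial position anti to the carbamate nitrogen, as in the target, and no enamine can form because the neighbouring carbon is quaternary.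

**Compound list**
1 | D-β-homoproline, (R)-2-(pyrrolidin-2-yl)acetic acid | OC(=O)C[C@H]1CCCN1 | starting material
2 | (R)-2-[1-(benzyloxycarbonyl)pyrrolidin-2-yl]acetic acid | OC(=O)C[C@H]1CCCN1C(=O)OCc1ccccc1 | intermediate
3 | benzyl (R)-2-(2-hydroxyethyl)pyrrolidine-1-carboxylate | OCC[C@H]1CCCN1C(=O)OCc1ccccc1 | intermediate
4 | benzyl (R)-2-(2-oxoethyl)pyrrolidine-1-carboxylate | O=CC[C@H]1CCCN1C(=O)OCc1ccccc1 | intermediate
5 | methyl (2E)-4-[(2R)-1-(benzyloxycarbonyl)pyrrolidin-2-yl]-2-cyanobut-2-enoate | COC(=O)/C(C#N)=C/C[C@H]1CCCN1C(=O)OCc1ccccc1 | intermediate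
6 | 4-methylpent-1-en-3-one (isopropyl vinyl ketone) | C=CC(=O)C(C)C | starting material
7 | benzyl (2R)-2-[(2S)-2-(1-cyano-2-methoxy-2-oxoethyl)-3,3-dimethyl-4-oxohex-5-en-1-yl]pyrrolidine-1-carboxylate (both epimers at the cyanoacetate carbon) | C=CC(=O)C(C)(C)[C@H](C(C#N)C(=O)OC)C[C@H]1CCCN1C(=O)OCc1ccccc1 | intermediate
8 | methyl (1R,2R)-2-{[(2R)-1-(benzyloxycarbonyl)pyrrolidin-2-yl]methyl}-1-cyano-3,3-dimethyl-4-oxocyclohexane-1-carboxylate | CC1(C)C(=O)CC[C@](C(=O)OC)(C#N)[C@@H]1C[C@H]1CCCN1C(=O)OCc1ccccc1 | intermediate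
9 | methyl (1R,2R)-2-{[(2R)-1-(benzyloxycarbonyl)pyrrolidin-2-yl]methyl}-1-carbamoyl-3,3-dimethyl-4-oxocyclohexane-1-carboxylate | CC1(C)C(=O)CC[C@](C(=O)OC)(C(N)=O)[C@@H]1C[C@H]1CCCN1C(=O)OCc1ccccc1 | intermediate
10 | methyl (1S,2R)-2-{[(2R)-1-(benzyloxycarbonyl)pyrrolidin-2-yl]methyl}-1-isocyanato-3,3-dimethyl-4-oxocyclohexane-1-carboxylate | CC1(C)C(=O)CC[C@](C(=O)OC)(N=C=O)[C@@H]1C[C@H]1CCCN1C(=O)OCc1ccccc1 | intermediate
11 | methyl (1S,2R)-1-{[(benzyloxy)carbonyl]amino}-2-{[(2R)-1-(benzyloxycarbonyl)pyrrolidin-2-yl]methyl}-3,3-dimethyl-4-oxocyclohexane-1-carboxylate | CC1(C)C(=O)CC[C@](C(=O)OC)(NC(=O)OCc2ccccc2)[C@@H]1C[C@H]1CCCN1C(=O)OCc1ccccc1 | intermediate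
12 | phenylhydrazone of 11 | CC1(C)C(=NNc2ccccc2)CC[C@](C(=O)OC)(NC(=O)OCc2ccccc2)[C@@H]1C[C@H]1CCCN1C(=O)OCc1ccccc1 | intermediate
13 | methyl (2R,3S)-3-{[(benzyloxy)carbonyl]amino}-2-{[(2R)-1-(benzyloxycarbonyl)pyrrolidin-2-yl]methyl}-1,1-dimethyl-2,3,4,9-tetrahydro-1H-carbazole-3-carboxylate | CC1(C)c2[nH]c3ccccc3c2C[C@](C(=O)OC)(NC(=O)OCc2ccccc2)[C@@H]1C[C@H]1CCCN1C(=O)OCc1ccccc1 | intermediate
14 | methyl (2R,3S)-3-amino-1,1-dimethyl-2-{[(2R)-pyrrolidin-2-yl]methyl}-2,3,4,9-tetrahydro-1H-carbazole-3-carboxylate | CC1(C)c2[nH]c3ccccc3c2C[C@](C(=O)OC)(N)[C@@H]1C[C@H]1CCCN1 | intermediate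
15 | methyl (2R,3S)-3-[(tert-butoxycarbonyl)amino]-2-{[(2R)-1-(tert-butoxycarbonyl)pyrrolidin-2-yl]methyl}-1,1-dimethyl-2,3,4,9-tetrahydro-1H-carbazole-3-carboxylate | CC1(C)c2[nH]c3ccccc3c2C[C@](C(=O)OC)(NC(=O)OC(C)(C)C)[C@@H]1C[C@H]1CCCN1C(=O)OC(C)(C)C | intermediate
16 | tert-butyl (2R)-2-{[(2R,3S)-3-[(tert-butoxycarbonyl)amino]-3-formyl-1,1-dimethyl-2,3,4,9-tetrahydro-1H-carbazol-2-yl]methyl}pyrrolidine-1-carboxylate | CC1(C)c2[nH]c3ccccc3c2C[C@](C=O)(NC(=O)OC(C)(C)C)[C@@H]1C[C@H]1CCCN1C(=O)OC(C)(C)C | intermediate
17 | tert-butyl (2R)-2-{[(2R,3S,4aS)-3-formyl-1,1-dimethyl-3,4a-(epiminocarbonyloxy)-2,3,4,4a-tetrahydro-1H-carbazol-2-yl]methyl}pyrrolidine-1-carboxylate | CC1(C)C2=Nc3ccccc3[C@@]23C[C@](C=O)(NC(=O)O3)[C@@H]1C[C@H]1CCCN1C(=O)OC(C)(C)C | intermediate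
18 | (2R,3S,4aS)-1,1-dimethyl-3,4a-(epiminocarbonyloxy)-2-{[(2R)-pyrrolidin-2-yl]methyl}-2,3,4,4a-tetrahydro-1H-carbazole-3-carbaldehyde | CC1(C)C2=Nc3ccccc3[C@@]23C[C@](C=O)(NC(=O)O3)[C@@H]1C[C@H]1CCCN1 | intermediate
19 | penicimutamide B (carbinolamine carbon R, quaternary C–N carbon S, ring-C CH R, pyrrolidine CH R, C4a S) | CC1(C)C2=Nc3ccccc3[C@@]23C[C@]2(NC(=O)O3)[C@@H]1C[C@H]1CCCN1[C@@H]2O | target

**Count and risks**
Total step count: 12. Longest linear sequence: 12 steps (1 → 19); ketone 6 is a purchased partner.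

The three steps most likely to fail:

Step 5 (Proposed new method). The tetrasubstituted aminodiene may form too slowly, the vinyl ketone may polymerise or be consumed by aza-Michael addition of the catalyst, the acceptor may drift out of conjugation, and face selection by the catalyst at the CH centre may be poor. The fallback sets out from 5 and 6 and comes back at 8, using known chemistry: 6 is deprotonated at its only α-hydrogen with LiN(i-Pr)2 in THF at −78 °C to the cross-conjugated lithium dienolate, which adds to 5 and closes in an anionic Michael–Michael annulation under the same substrate control for the quaternary centre. Without a catalyst the ring CH centre is not controlled relative to the pyrrolidine, so 8 is accompanied by methyl (1S,2S)-2-{[(2R)-1-(benzyloxycarbonyl)pyrrolidin-2-yl]methyl}-1-cyano-3,3-dimethyl-4-oxocyclohexane-1-carboxylate F1, which is removed by chromatography.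

Step 11. The oxidation may take other courses: capture of the activated indole by acetate or by the aldehyde oxygen instead of the carbamate, a 1,2-shift of the 3-oxyindolenine to an oxindole, or over-oxidation. The fallback sets out from 16 and comes back at 17 and separates C–O bond formation from ring closure. The indole 2,3-bond is hydroxylated with m-chloroperbenzoic acid in CH2Cl2 at −40 °C, the peracid being guided by hydrogen bonding to the carbamate N–H to the face syn to nitrogen, to give tert-butyl (2R)-2-{[(2R,3S,4aS)-3-[(tert-butoxycarbonyl)amino]-3-formyl-4a-hydroxy-1,1-dimethyl-2,3,4,4a-tetrahydro-1H-carbazol-2-yl]methyl}pyrrolidine-1-carboxylate F2. NaH in THF (0 → 50 °C) then closes the tertiary alkoxide onto the Boc carbonyl with loss of tert-butoxide to give 17.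

Step 10. The hydride may over-reduce the ester to the alcohol, stall at the neopentyl ester, or attack a carbamate. The fallback sets out from 15 and comes back at 16 by full reduction and re-oxidation: LiBH4 in THF (0 °C → rt) reduces the ester to tert-butyl (2R)-2-{[(2R,3S)-3-[(tert-butoxycarbonyl)amino]-3-(hydroxymethyl)-1,1-dimethyl-2,3,4,9-tetrahydro-1H-carbazol-2-yl]methyl}pyrrolidine-1-carboxylate F3, and Dess–Martin periodinane in CH2Cl2 oxidises the primary alcohol to 16.

**Further compounds**
F1 | step 5 | methyl (1S,2S)-2-{[(2R)-1-(benzyloxycarbonyl)pyrrolidin-2-yl]methyl}-1-cyano-3,3-dimethyl-4-oxocyclohexane-1-carboxylate | CC1(C)C(=O)CC[C@@](C(=O)OC)(C#N)[C@H]1C[C@H]1CCCN1C(=O)OCc1ccccc1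
F2 | step 11 | tert-butyl (2R)-2-{[(2R,3S,4aS)-3-[(tert-butoxycarbonyl)amino]-3-formyl-4a-hydroxy-1,1-dimethyl-2,3,4,4a-tetrahydro-1H-carbazol-2-yl]methyl}pyrrolidine-1-carboxylate | CC1(C)C2=Nc3ccccc3[C@@]2(O)C[C@](C=O)(NC(=O)OC(C)(C)C)[C@@H]1C[C@H]1CCCN1C(=O)OC(C)(C)C
F3 | step 10 | tert-butyl (2R)-2-{[(2R,3S)-3-[(tert-butoxycarbonyl)amino]-3-(hydroxymethyl)-1,1-dimethyl-2,3,4,9-tetrahydro-1H-carbazol-2-yl]methyl}pyrrolidine-1-carboxylate | CC1(C)c2[nH]c3ccccc3c2C[C@](CO)(NC(=O)OC(C)(C)C)[C@@H]1C[C@H]1CCCN1C(=O)OC(C)(C)C
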